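**Strategy.** The cyclohexene is made as a cyclohex-2-enone by a two-carbon ring expansion. A 4,4-dimethylcyclobutenone that already carries the whole side chain takes up vinyllithium. The alkoxide opens (4π) to a trienolate whose ends are the vinyl CH2 and the CMe2 carbon, and 6π-electrocyclization joins exactly these two atoms, closing the six-membered ring and creating the quaternary carbon. The step exploits the adjacency of ring CH2 (C5) and gem-dimethyl carbon (C6) and places a ketone at C3, the later alkene CH. That ketone then sets C1: CBS reduction and a suprafacial reductive 1,3-transposition deliver hydrogen to C1 and shift the double bond to C2=C3. Arachidonoylation ends the route.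

Key step: step 7

Remark on numbering: ring atoms are C1 (stereogenic CH, S in the target), C2 (C–CH3), C3 (=CH), C4 and C5 (CH2), C6 (CMe2); side-chain carbons C1′ to C9′ count outward from the ring.
Assumption: (2E,6E)-farnesol, arachidonic acid, isobutyryl chloride and 1-ethoxyprop-1-yne are taken as commercial.

Step 1
Reactants: 1 (2E,6E)-farnesol
Product: 2 (2E,6E)-farnesyl tert-butyldiphenylsilyl ether
Conditions: TBDPSCl, imidazole, DMF, 0 °C → rt
Reagents that add atoms: tert-butyl(chloro)diphenylsilane, CC(C)(C)[Si](Cl)(c1ccccc1)c1ccccc1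
Why: Standard silylation of the primary allylic alcohol (silyl ether protection); the TBDPS group should survive the later organolithium and dilute-acid steps.

Step 2
Reactants: 2 (2E,6E)-farnesyl tert-butyldiphenylsilyl ether
Product: 4 racemic 10,11-epoxide of 2, via bromohydrin 3 (not isolated)
Conditions: NBS, THF/H2O, 0 °C; then K2CO3, MeOH, rt
Reagents that add atoms: water, O
Why: Bromohydrin formation in aqueous THF is expected to favour the terminal trisubstituted alkene (the 2,3-alkene is deactivated by the allylic oxygen), and base closes the bromohydrin to the epoxide (intramolecular Williamson reaction); the new stereocentre is racemic and is destroyed in step 3.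

Step 3
Reactants: 4 racemic 10,11-epoxide of 2
Product: 6 (4E,8E)-10-(tert-butyldiphenylsilyloxy)-4,8-dimethyldeca-4,8-dienoic acid, via aldehyde 5 (not isolated)
Conditions: H5IO6, THF/Et2O, 0 °C; then NaClO2, NaH2PO4, 2-methyl-2-butene, t-BuOH/H2O, rt
Reagents that add atoms: sodium chlorite, [Na+].[O-]Cl=O
Why: Periodic acid hydrolyses the epoxide and cleaves the glycol to aldehyde 5 and acetone, and Pinnick oxidation of the crude aldehyde should give the acid without touching the alkenes or the silyl ether.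

Step 4
Reactants: 6 (4E,8E)-10-(tert-butyldiphenylsilyloxy)-4,8-dimethyldeca-4,8-dienoic acid
Product: 8 tert-butyl{[(2E,6E)-9-iodo-3,7-dimethylnona-2,6-dien-1-yl]oxy}diphenylsilane, via Barton ester 7 (not isolated)
Conditions: 1-hydroxypyridine-2(1H)-thione, DCC, DMAP (cat.), CH2Cl2, 0 °C → rt, dark; then CHI3, hν (tungsten lamp), rt
Reagents that add atoms: iodoform, IC(I)I
Why: Barton decarboxylative iodination: photolysis of thiohydroxamate ester 7 gives the C1′ radical after loss of CO2, which should abstract iodine from iodoform faster than it adds reversibly to the neighbouring alkene, so the E-alkenes are kept and the chain is shortened by the one carbon required.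

Step 5
Reactants: 9 isobutyryl chloride, 10 1-ethoxyprop-1-yne
Product: 12 3-ethoxy-2,4,4-trimethylcyclobut-2-en-1-one, via dimethylketene 11 (not isolated)
Conditions: Et3N, Et2O, reflux (slow addition of 9)
Reagents that add atoms: none
Why: Ketene–ynol ether [2+2] cycloaddition; the nucleophilic methyl-bearing alkyne carbon bonds to the ketene carbonyl carbon, which places the methyl next to C=O and the ethoxy group next to CMe2.

Step 6
Reactants: 8 tert-butyl{[(2E,6E)-9-iodo-3,7-dimethylnona-2,6-dien-1-yl]oxy}diphenylsilane, 12 3-ethoxy-2,4,4-trimethylcyclobut-2-en-1-one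
Product: 15 3-[(3E,7E)-9-(tert-butyldiphenylsilyloxy)-4,8-dimethylnona-3,7-dien-1-yl]-2,4,4-trimethylcyclobut-2-en-1-one, via alkyllithium 13 (not isolated), via lithium alkoxide 14 (not isolated)
Conditions: t-BuLi (2.1 equiv), Et2O/pentane, −78 °C; then 12, −78 → 0 °C; then 1 M HCl, THF, 0 °C
Reagents that add atoms: water, O
Why: Lithium–iodine exchange gives primary alkyllithium 13, which adds 1,2 to the vinylogous ester; dilute acid then effects the Stork–Danheiser transposition (loss of water and ethanol) to the 3-alkylcyclobutenone, whose carbonyl carbon is the future C3 and whose CMe2 is the future C6.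

Step 7
Reactants: 15 3-[(3E,7E)-9-(tert-butyldiphenylsilyloxy)-4,8-dimethylnona-3,7-dien-1-yl]-2,4,4-trimethylcyclobut-2-en-1-one
Product: 19 3-[(3E,7E)-9-(tert-butyldiphenylsilyloxy)-4,8-dimethylnona-3,7-dien-1-yl]-2,4,4-trimethylcyclohex-2-en-1-one, via lithium cyclobutenolate 16 (not isolated), via lithium trienolate 17 (not isolated), via lithium cyclohexadienolate 18 (not isolated)
Conditions: vinyllithium (from tributyl(vinyl)stannane and n-BuLi, THF, −78 °C), THF, −78 °C → 23 °C; then aq. NH4Cl
Reagents that add atoms: vinyllithium, [Li]C=C (made in the flask from tributyl(vinyl)stannane, C=C[Sn](CCCC)(CCCC)CCCC, and n-BuLi)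
Why: Vinyllithium adds 1,2 to the strained ketone of 15, and lithium cyclobutenolate 16 undergoes oxyanion-accelerated conrotatory 4π opening of the temporary C3–C6 bond with the oxido group turning outward, so that the vinyl group is cis to C1 in trienolate 17, whose termini are the vinyl CH2 (C5) and the CMe2 carbon (C6). Disrotatory 6π-electrocyclization of 17 then closes the six-membered ring by forming the C5–C6 bond and the quaternary centre, giving cross-conjugated dienolate 18, which is protonated at C4 on work-up to enone 19. The closest known reaction type is the alkoxide-accelerated ring expansion of cyclobutenones with alkenyllithiums to cyclohex-2-enones, here ending at a fully substituted terminus. The four-membered ring is opened in the 4π conrotatory mode and the six-membered ring is closed in the 6π disrotatory mode; no stereocentre is formed, because C1 stays sp2 and is set later from the C3 ketone that this step installs. The step needs 1,2- over 1,4-addition (secured by the strained carbonyl and the hard organolithium), outward rotation of the oxido group (its intrinsic donor preference) and a regiodefined trienolate without proton shuffling to C1′ (secured because the trienolate arises by bond cleavage at low temperature, not by deprotonation). A [1,3]-shift of 16, should it compete, would lead to the same dienolate 18.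

Step 8
Reactants: 19 3-[(3E,7E)-9-(tert-butyldiphenylsilyloxy)-4,8-dimethylnona-3,7-dien-1-yl]-2,4,4-trimethylcyclohex-2-en-1-one
Product: 20 (1R)-3-[(3E,7E)-9-(tert-butyldiphenylsilyloxy)-4,8-dimethylnona-3,7-dien-1-yl]-2,4,4-trimethylcyclohex-2-en-1-ol
Conditions: (S)-2-methyl-CBS-oxazaborolidine (0.3 equiv), catecholborane, toluene, −78 → −40 °C; then MeOH, aq. NaOH
Reagents that add atoms: none
Why: Corey–Bakshi–Shibata reduction; the ketone is flanked by the fully substituted alkene carbon C2 (large) and CH2 C4 (small), so the (S)-catalyst should give the (R)-carbinol at C3 (a temporary stereocentre), and catecholborane leaves the isolated alkenes alone.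

Step 9
Reactants: 20 (1R)-3-[(3E,7E)-9-(tert-butyldiphenylsilyloxy)-4,8-dimethylnona-3,7-dien-1-yl]-2,4,4-trimethylcyclohex-2-en-1-ol
Product: 23 tert-butyl{[(2E,6E)-3,7-dimethyl-9-[(1S)-2,6,6-trimethylcyclohex-2-en-1-yl]nona-2,6-dien-1-yl]oxy}diphenylsilane, via sulfonylhydrazine 21 (not isolated), via allylic diazene 22 (not isolated)
Conditions: 2-nitrobenzenesulfonylhydrazide (NBSH), PPh3, DEAD, N-methylmorpholine, −30 °C → 23 °C
Reagents that add atoms: none
Why: Myers reductive 1,3-transposition: Mitsunobu displacement by NBSH inverts C3, loss of sulfinic acid gives allylic diazene 22, and its retro-ene loss of N2 transfers hydrogen suprafacially to C1, so the (R)-C3–O bond is translated into the (S)-C1–H stereocentre while the double bond moves to C2=C3.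

Step 10
Reactants: 23 tert-butyl{[(2E,6E)-3,7-dimethyl-9-[(1S)-2,6,6-trimethylcyclohex-2-en-1-yl]nona-2,6-dien-1-yl]oxy}diphenylsilane
Product: 24 (2E,6E)-3,7-dimethyl-9-[(1S)-2,6,6-trimethylcyclohex-2-en-1-yl]nona-2,6-dien-1-ol
Conditions: TBAF, AcOH, THF, rt
Reagents that add atoms: none
Why: Fluoride-mediated desilylation (buffered with acetic acid) should free the primary allylic alcohol without affecting the alkenes or C1.

Step 11
Reactants: 24 (2E,6E)-3,7-dimethyl-9-[(1S)-2,6,6-trimethylcyclohex-2-en-1-yl]nona-2,6-dien-1-ol, 25 arachidonic acid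
Product: 26 (2E,6E)-3,7-dimethyl-9-[(1S)-2,6,6-trimethylcyclohex-2-en-1-yl]nona-2,6-dien-1-yl (5Z,8Z,11Z,14Z)-icosa-5,8,11,14-tetraenoate (CNP0207506.1)
Conditions: DCC, DMAP (cat.), CH2Cl2, 0 °C → rt, argon, dark
Reagents that add atoms: none
Why: Steglich esterification of the primary alcohol under neutral conditions should keep the skipped Z-tetraene and the C1 stereocentre intact.

**Compound list**

1 | (2E,6E)-farnesol | CC(C)=CCC/C(C)=C/CC/C(C)=C/CO | starting material
2 | (2E,6E)-farnesyl tert-butyldiphenylsilyl ether | CC(C)=CCC/C(C)=C/CC/C(C)=C/CO[Si](c1ccccc1)(c1ccccc1)C(C)(C)C | intermediate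
3 | racemic 10-bromo-11-hydroxy bromohydrin of 2 | CC(C)(O)C(Br)CC/C(C)=C/CC/C(C)=C/CO[Si](c1ccccc1)(c1ccccc1)C(C)(C)C | intermediate
4 | racemic 10,11-epoxide of 2 | CC1(C)OC1CC/C(C)=C/CC/C(C)=C/CO[Si](c1ccccc1)(c1ccccc1)C(C)(C)C | intermediate
5 | (4E,8E)-10-(tert-butyldiphenylsilyloxy)-4,8-dimethyldeca-4,8-dienal | O=CCC/C(C)=C/CC/C(C)=C/CO[Si](c1ccccc1)(c1ccccc1)C(C)(C)C | intermediate
6 | (4E,8E)-10-(tert-butyldiphenylsilyloxy)-4,8-dimethyldeca-4,8-dienoic acid | OC(=O)CC/C(C)=C/CC/C(C)=C/CO[Si](c1ccccc1)(c1ccccc1)C(C)(C)C | intermediate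
7 | 2-thioxopyridin-1(2H)-yl ester of 6 (Barton ester) | S=C1C=CC=CN1OC(=O)CC/C(C)=C/CC/C(C)=C/CO[Si](c1ccccc1)(c1ccccc1)C(C)(C)C | intermediate
8 | tert-butyl{[(2E,6E)-9-iodo-3,7-dimethylnona-2,6-dien-1-yl]oxy}diphenylsilane | ICC/C(C)=C/CC/C(C)=C/CO[Si](c1ccccc1)(c1ccccc1)C(C)(C)C | intermediate
9 | isobutyryl chloride (2-methylpropanoyl chloride) | CC(C)C(=O)Cl | starting material
10 | 1-ethoxyprop-1-yne | CCOC#CC | starting material
11 | dimethylketene | CC(C)=C=O | intermediate
12 | 3-ethoxy-2,4,4-trimethylcyclobut-2-en-1-one | CCOC1=C(C)C(=O)C1(C)C | intermediate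
13 | (3E,7E)-9-(tert-butyldiphenylsilyloxy)-4,8-dimethylnona-3,7-dien-1-yllithium | [Li]CC/C(C)=C/CC/C(C)=C/CO[Si](c1ccccc1)(c1ccccc1)C(C)(C)C | intermediate
14 | lithium 3-ethoxy-2,4,4-trimethyl-1-[(3E,7E)-9-(tert-butyldiphenylsilyloxy)-4,8-dimethylnona-3,7-dien-1-yl]cyclobut-2-en-1-olate (racemic) | [Li+].CCOC1=C(C)C([O-])(CC/C(C)=C/CC/C(C)=C/CO[Si](c2ccccc2)(c2ccccc2)C(C)(C)C)C1(C)C | intermediate
15 | 3-[(3E,7E)-9-(tert-butyldiphenylsilyloxy)-4,8-dimethylnona-3,7-dien-1-yl]-2,4,4-trimethylcyclobut-2-en-1-one | CC1=C(CC/C(C)=C/CC/C(C)=C/CO[Si](c2ccccc2)(c2ccccc2)C(C)(C)C)C(C)(C)C1=O | intermediate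
16 | lithium 1-ethenyl-2,4,4-trimethyl-3-(side chain)cyclobut-2-en-1-olate (racemic) | [Li+].C=CC1([O-])C(C)=C(CC/C(C)=C/CC/C(C)=C/CO[Si](c2ccccc2)(c2ccccc2)C(C)(C)C)C1(C)C | intermediate
17 | lithium trienolate (3-oxido-hexatriene with vinyl cis to C1; termini C5 and C6) | [Li+].C=C/C([O-])=C(C)\C(CC/C(C)=C/CC/C(C)=C/CO[Si](c1ccccc1)(c1ccccc1)C(C)(C)C)=C(C)C | intermediate
18 | lithium cyclohexadienolate (O–C3=C4 and C1=C2) | [Li+].CC1=C(CC/C(C)=C/CC/C(C)=C/CO[Si](c2ccccc2)(c2ccccc2)C(C)(C)C)C(C)(C)CC=C1[O-] | intermediate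
19 | 3-[(3E,7E)-9-(tert-butyldiphenylsilyloxy)-4,8-dimethylnona-3,7-dien-1-yl]-2,4,4-trimethylcyclohex-2-en-1-one | CC1=C(CC/C(C)=C/CC/C(C)=C/CO[Si](c2ccccc2)(c2ccccc2)C(C)(C)C)C(C)(C)CCC1=O | intermediate
20 | (1R)-3-[(3E,7E)-9-(tert-butyldiphenylsilyloxy)-4,8-dimethylnona-3,7-dien-1-yl]-2,4,4-trimethylcyclohex-2-en-1-ol | CC1=C(CC/C(C)=C/CC/C(C)=C/CO[Si](c2ccccc2)(c2ccccc2)C(C)(C)C)C(C)(C)CC[C@H]1O | intermediate
21 | N-[(1S)-3-(side chain)-2,4,4-trimethylcyclohex-2-en-1-yl]-2-nitrobenzenesulfonohydrazide | CC1=C(CC/C(C)=C/CC/C(C)=C/CO[Si](c2ccccc2)(c2ccccc2)C(C)(C)C)C(C)(C)CC[C@@H]1N(N)S(=O)(=O)c1ccccc1[N+](=O)[O-] | intermediate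
22 | (1S)-allylic diazene | CC1=C(CC/C(C)=C/CC/C(C)=C/CO[Si](c2ccccc2)(c2ccccc2)C(C)(C)C)C(C)(C)CC[C@@H]1N=N | intermediate
23 | tert-butyl{[(2E,6E)-3,7-dimethyl-9-[(1S)-2,6,6-trimethylcyclohex-2-en-1-yl]nona-2,6-dien-1-yl]oxy}diphenylsilane | CC(C)(C)[Si](c1ccccc1)(c1ccccc1)OC/C=C(\C)CC/C=C(\C)CC[C@@H]1C(C)=CCCC1(C)C | intermediate
24 | (2E,6E)-3,7-dimethyl-9-[(1S)-2,6,6-trimethylcyclohex-2-en-1-yl]nona-2,6-dien-1-ol | OC/C=C(\C)CC/C=C(\C)CC[C@@H]1C(C)=CCCC1(C)C | intermediate
25 | arachidonic acid, (5Z,8Z,11Z,14Z)-icosa-5,8,11,14-tetraenoic acid | CCCCC/C=C\C/C=C\C/C=C\C/C=C\CCCC(=O)O | starting material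
26 | (2E,6E)-3,7-dimethyl-9-[(1S)-2,6,6-trimethylcyclohex-2-en-1-yl]nona-2,6-dien-1-yl (5Z,8Z,11Z,14Z)-icosa-5,8,11,14-tetraenoate | CCCCC/C=C\C/C=C\C/C=C\C/C=C\CCCC(=O)OC/C=C(\C)CC/C=C(\C)CC[C@@H]1C(C)=CCCC1(C)C | target

**Step count and risks**

Total step count: 11. Longest linear sequence: 10 (steps 1–4 and 6–11).

Steps most likely to fail:

1. Step 7. The fully substituted trienolate may not reach the near-planar geometry needed for closure at the CMe2 terminus, so that it is protonated to an open dienone or isomerises by a [1,7]-hydrogen shift before the ring forms. Fallback, setting out from 8 and coming back at 19: the same C5–C6 closure is run on a less substituted triene that has hydrogen on C1, and the side chain is attached afterwards. Wittig reaction of isobutyraldehyde with 2-(triphenylphosphoranylidene)propanal should give (E)-2,4-dimethylpent-2-enal F1; vinylmagnesium bromide gives (E)-4,6-dimethylhepta-1,4-dien-3-ol F2, and MnO2 gives the cross-conjugated dienone (E)-4,6-dimethylhepta-1,4-dien-3-one F3. KOt-Bu in t-BuOH/THF removes the γ-hydrogen at C6, and the trienolate closes in the isophorone manner (C5–C6) to 2,4,4-trimethylcyclohex-2-en-1-one F4. Iodide 8 is converted with magnesium into the Grignard reagent F5, which adds to F4 under CuBr·SMe2 catalysis in the presence of Me3SiCl to give the racemic silyl enol ether F6. Saegusa–Ito oxidation (Pd(OAc)2, MeCN) returns enone 19.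

2. Step 9. The Mitsunobu displacement at the hindered allylic carbinol may be sluggish and divert to elimination or allylic scrambling, which would erode the transfer of chirality to C1. Fallback, setting out from 20 and coming back at 23: formylation (HCO2H, DCC, DMAP) gives the allylic formate F7. Heating with Pd(OAc)2 and n-Bu3P (zerovalent palladium formed in the flask) in THF effects Tsuji–Trost-type formate hydrogenolysis: ionisation anti to the formate, loss of CO2 and delivery of hydride from palladium to the more substituted terminus C1 should give 23 with the same (S) configuration.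

3. Step 5. Dimerisation of the ketene and polymerisation of the ynol ether may outpace the [2+2] cycloaddition. Fallback, setting out from 9 and coming back at 12: 9, Et3N and commercial ethoxyethyne give the well-precedented 3-ethoxy-4,4-dimethylcyclobut-2-en-1-one F8. N-Iodosuccinimide iodinates the electron-rich α-carbon to give 3-ethoxy-2-iodo-4,4-dimethylcyclobut-2-en-1-one F9, and Stille methylation (Me4Sn, Pd(PPh3)4, CuI, DMF) installs the methyl group to return 12.

**Further compounds**

F1 | step 7 | (E)-2,4-dimethylpent-2-enal | CC(C)/C=C(\C)C=O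
F2 | step 7 | (E)-4,6-dimethylhepta-1,4-dien-3-ol | CC(C)/C=C(\C)C(O)C=C
F3 | step 7 | (E)-4,6-dimethylhepta-1,4-dien-3-one | CC(C)/C=C(\C)C(=O)C=C
F4 | step 7 | 2,4,4-trimethylcyclohex-2-en-1-one | CC1=CC(C)(C)CCC1=O
F5 | step 7 | (3E,7E)-9-(tert-butyldiphenylsilyloxy)-4,8-dimethylnona-3,7-dien-1-ylmagnesium iodide | I[Mg]CC/C(C)=C/CC/C(C)=C/CO[Si](c1ccccc1)(c1ccccc1)C(C)(C)C
F6 | step 7 | racemic trimethylsilyl enol ether of 3-(side chain)-2,4,4-trimethylcyclohexanone | CC1=C(O[Si](C)(C)C)CCC(C)(C)C1CC/C(C)=C/CC/C(C)=C/CO[Si](c1ccccc1)(c1ccccc1)C(C)(C)C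
F7 | step 9 | (1R)-3-(side chain)-2,4,4-trimethylcyclohex-2-en-1-yl formate | CC1=C(CC/C(C)=C/CC/C(C)=C/CO[Si](c2ccccc2)(c2ccccc2)C(C)(C)C)C(C)(C)CC[C@H]1OC=O
F8 | step 5 | 3-ethoxy-4,4-dimethylcyclobut-2-en-1-one | CCOC1=CC(=O)C1(C)C
F9 | step 5 | 3-ethoxy-2-iodo-4,4-dimethylcyclobut-2-en-1-one | CCOC1=C(I)C(=O)C1(C)C
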